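**Plan**

- Cuts, in retrosynthetic order: the acid to its methyl ester; the carbinol C7'–C8' bond of the side chain (Ni/Cr coupling); the (E)-C3'=C4' alkene together with C5'–C6' (Claisen); the acrylate C–CO2Me bond (alkyne methoxycarbonylation); last, the oxane at O1–C6 and C2–C3.
- Enabling feature: in the oxane ring, O1–C2 is the O=C of a former aldehyde, and C3–C4–C5–C6 is a butane-1,4-diyl unit with CH2 termini and a single branch at C5. These are the four carbons of symmetric (E)-1,4-dibromobut-2-ene, used as a nucleophile at C3 and an electrophile at C6.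
- Forward order: SN2' desymmetrisation of the dibromide (sets C5), then a one-flask [4+2] annulation with a silylpropynal (oxane ring and C2), alkyne to acrylate, then the chain is grown outward: isopropenyl addition, Claisen rearrangement, Ni/Cr coupling with the enol triflate of 6-methylhept-5-en-2-one, saponification.
- Stereochemistry: C5 from a chiral Cu catalyst; C2 from a chiral Ti bis-sulfonamide catalyst, so the 2,5-trans relationship is the sum of two reagent-controlled centres with no epimerisable carbon; the (E)-alkene from a chair Claisen transition state; the (7'R)-carbinol from a chiral sulfonamide-ligated alkenylchromium reagent.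

Key step: step 2

Remark: the sense of induction of the chiral ligands in steps 1 and 9 is taken from their model reactions, and the ligand enantiomer is chosen so that (S)-4 and the (7R)-carbinol result.

**Step 1**
Reactants: 1 (3-bromopropoxy)(tert-butyl)dimethylsilane; 2 (E)-1,4-dibromobut-2-ene
Product: 4 tert-butyl{[(4S)-4-(bromomethyl)hex-5-en-1-yl]oxy}dimethylsilane, via Grignard reagent 3 (not isolated)
Conditions: 1, Mg, Et2O, rt; then added slowly to 2, CuBr·SMe2 (3 mol%), chiral BINOL-derived phosphoramidite (4 mol%), CH2Cl2, −78 °C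
Reagents that add atoms: none
Why: Cu-catalysed asymmetric allylic alkylation (SN2') of the symmetric dibromide: the alkylcopper formed from 3 attacks the alkene carbon γ to one bromide, anti to the leaving group, the chiral ligand selects the enantiotopic face and so sets the future ring C5, and the remaining bromide, no longer allylic, stays untouched.

**Step 2**
Reactants: 4 tert-butyl{[(4S)-4-(bromomethyl)hex-5-en-1-yl]oxy}dimethylsilane; 5 3-[tri(propan-2-yl)silyl]prop-2-ynal
Product: 9 tert-butyldimethyl{3-[(3S,6R)-6-{[tri(propan-2-yl)silyl]ethynyl}oxan-3-yl]propoxy}silane, via alkyldiethylborane 6 (not isolated), via dialkylzinc 7 (not isolated), via potassium alkoxide 8 (not isolated)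
Conditions: Et2BH, Et2O, 0 °C → rt; Et2Zn (neat), 0 °C, then vacuum; toluene, Ti(OiPr)4, (1S,2S)-1,2-bis(trifluoromethanesulfonamido)cyclohexane (8 mol%), 5 (limiting), −20 °C; then t-BuOK, THF, 0 °C → rt
Reagents that add atoms: none
Why: Anti-Markovnikov hydroboration of the vinyl group puts boron on the future C3, boron–zinc exchange gives the dialkylzinc, the chiral titanium bis-sulfonamide complex transfers this alkyl group to the aldehyde carbon (C2–C3 bond), and the alkoxide, released as its potassium salt, displaces the primary bromide (O1–C6 bond). The closest known reaction types are the catalytic asymmetric addition of functionalised dialkylzincs (made by boron–zinc exchange) to aldehydes, silylpropynals included, and the intramolecular Williamson etherification of δ-halo alkoxides. The oxane ring closes by a 6-exo-tet SN2 substitution at the CH2Br carbon. C2 is set by the catalyst, which directs alkyl transfer to the Re face of the aldehyde (the (1S,2S) ligand, mirror image of the (1R,2R)/Si-face pairing), independently of the remote C5. The step needs chemoselectivity (the organozinc must spare the primary bromide, which dialkylzincs do, and ring closure must beat elimination, which the six-membered closure onto a primary carbon should secure) and an untouched C5, which bears no acidic hydrogen and is not a reacting centre.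

**Step 3**
Reactants: 9 tert-butyldimethyl{3-[(3S,6R)-6-{[tri(propan-2-yl)silyl]ethynyl}oxan-3-yl]propoxy}silane
Product: 10 3-[(3S,6R)-6-ethynyloxan-3-yl]propan-1-ol
Conditions: TBAF, THF, 0 °C → rt
Reagents that add atoms: none
Why: Fluoride-mediated desilylation should remove the alkynyl silyl group and the silyl ether in one operation without touching either stereocentre.

**Step 4**
Reactants: 10 3-[(3S,6R)-6-ethynyloxan-3-yl]propan-1-ol
Product: 11 methyl 2-[(2R,5S)-5-(3-hydroxypropyl)oxan-2-yl]prop-2-enoate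
Conditions: Pd(OAc)2 (1 mol%), diphenyl(2-pyridyl)phosphine, MeSO3H, CO (10 bar), MeOH, 45 °C
Reagents that add atoms: carbon monoxide, [C-]#[O+]; methanol, CO
Why: Branch-selective Pd-catalysed methoxycarbonylation of a terminal alkyne (Drent type, pyridylphosphine proton relay) adds H and CO2Me across the triple bond with the ester on the internal carbon, giving the 2-substituted acrylate; methanol as solvent should outcompete the substrate hydroxyl.

**Step 5**
Reactants: 11 methyl 2-[(2R,5S)-5-(3-hydroxypropyl)oxan-2-yl]prop-2-enoate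
Product: 12 methyl 2-[(2R,5R)-5-(3-oxopropyl)oxan-2-yl]prop-2-enoate
Conditions: TEMPO (10 mol%), PhI(OAc)2, CH2Cl2, rt
Reagents that add atoms: none
Why: TEMPO-catalysed oxidation should convert the primary alcohol into the aldehyde without over-oxidation and leave the acrylate and both stereocentres alone (the C5 descriptor changes by priority only).

**Step 6**
Reactants: 12 methyl 2-[(2R,5R)-5-(3-oxopropyl)oxan-2-yl]prop-2-enoate; 13 2-bromopropene
Product: 14 methyl 2-[(2R,5S)-5-(3-hydroxy-4-methylpent-4-en-1-yl)oxan-2-yl]prop-2-enoate (both carbinol epimers)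
Conditions: CrCl2, NiCl2 (2 mol%), DMF, rt
Reagents that add atoms: none
Why: Nozaki–Hiyama–Kishi coupling: the isopropenylchromium species adds to the aldehyde only, not to the acrylate ester; the new carbinol centre forms as a mixture of epimers, which is harmless because step 7 erases it.

**Step 7**
Reactants: 14 methyl 2-[(2R,5S)-5-(3-hydroxy-4-methylpent-4-en-1-yl)oxan-2-yl]prop-2-enoate
Product: 16 methyl 2-[(2R,5S)-5-[(3E)-4-methyl-7-oxohept-3-en-1-yl]oxan-2-yl]prop-2-enoate, via allyl vinyl ether 15 (not isolated)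
Conditions: ethyl vinyl ether, Hg(OAc)2 (cat.), reflux; then toluene, BHT, 130 °C (sealed tube)
Reagents that add atoms: ethyl vinyl ether, C=COCC
Why: Transfer vinylation followed by Claisen rearrangement through a chair transition state, with the oxane-bearing chain equatorial to avoid a 1,3-diaxial clash, should give the (E)-trisubstituted alkene and the chain-extended aldehyde.

**Step 8**
Reactants: 17 6-methylhept-5-en-2-one
Product: 18 6-methylhepta-1,5-dien-2-yl trifluoromethanesulfonate
Conditions: LiN(i-Pr)2, THF, −78 °C; PhNTf2, −78 → 0 °C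
Reagents that add atoms: N-phenylbis(trifluoromethanesulfonimide), O=S(=O)(N(c1ccccc1)S(=O)(=O)C(F)(F)F)C(F)(F)F
Why: Kinetic deprotonation of the methyl ketone at the methyl group and O-triflation of the less substituted enolate should give the terminal enol triflate.

**Step 9**
Reactants: 16 methyl 2-[(2R,5S)-5-[(3E)-4-methyl-7-oxohept-3-en-1-yl]oxan-2-yl]prop-2-enoate; 18 6-methylhepta-1,5-dien-2-yl trifluoromethanesulfonate
Product: 19 methyl 2-[(2R,5S)-5-[(3E,7R)-7-hydroxy-4,12-dimethyl-8-methylidenetrideca-3,11-dien-1-yl]oxan-2-yl]prop-2-enoate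
Conditions: CrCl2, chiral oxazoline–sulfonamide ligand (Kishi type), Et3N, NiCl2 (cat.), THF/MeCN, rt
Reagents that add atoms: none
Why: Asymmetric Nozaki–Hiyama–Kishi coupling: Ni-mediated activation of the enol triflate, transfer to chromium and addition of the sulfonamide-ligated alkenylchromium to one face of the aldehyde should set the (7R)-carbinol under reagent control, the ring stereocentres being too remote to interfere.

**Step 10**
Reactants: 19 methyl 2-[(2R,5S)-5-[(3E,7R)-7-hydroxy-4,12-dimethyl-8-methylidenetrideca-3,11-dien-1-yl]oxan-2-yl]prop-2-enoate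
Product: 20 2-[(2R,5S)-5-[(3E,7R)-7-hydroxy-4,12-dimethyl-8-methylidenetrideca-3,11-dien-1-yl]oxan-2-yl]prop-2-enoic acid
Conditions: LiOH, THF/H2O, 0 °C → rt; then 1 M HCl to pH 3
Reagents that add atoms: lithium hydroxide, [Li+].[OH-]
Why: Saponification of the methyl ester and acidification should release the acrylic acid; the allylic C2–H is not acidic enough to isomerise under these mild conditions.

**Compound list**

1 | (3-bromopropoxy)(tert-butyl)dimethylsilane | CC(C)(C)[Si](C)(C)OCCCBr | starting material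
2 | (E)-1,4-dibromobut-2-ene | BrC/C=C/CBr | starting material
3 | {3-[(tert-butyldimethylsilyl)oxy]propyl}magnesium bromide | CC(C)(C)[Si](C)(C)OCCC[Mg]Br | intermediate
4 | tert-butyl{[(4S)-4-(bromomethyl)hex-5-en-1-yl]oxy}dimethylsilane | CC(C)(C)[Si](C)(C)OCCC[C@H](CBr)C=C | intermediate
5 | 3-[tri(propan-2-yl)silyl]prop-2-ynal | O=CC#C[Si](C(C)C)(C(C)C)C(C)C | starting material
6 | {(3R)-3-(bromomethyl)-6-[(tert-butyldimethylsilyl)oxy]hexyl}diethylborane | CC(C)(C)[Si](C)(C)OCCC[C@H](CBr)CCB(CC)CC | intermediate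
7 | bis{(3S)-3-(bromomethyl)-6-[(tert-butyldimethylsilyl)oxy]hexyl}zinc | CC(C)(C)[Si](C)(C)OCCC[C@H](CBr)CC[Zn]CC[C@@H](CBr)CCCO[Si](C)(C)C(C)(C)C | intermediate
8 | potassium (3R,6S)-6-(bromomethyl)-9-[(tert-butyldimethylsilyl)oxy]-1-[tri(propan-2-yl)silyl]non-1-yn-3-olate | CC(C)(C)[Si](C)(C)OCCC[C@H](CBr)CC[C@@H]([O-])C#C[Si](C(C)C)(C(C)C)C(C)C.[K+] | intermediate
9 | tert-butyldimethyl{3-[(3S,6R)-6-{[tri(propan-2-yl)silyl]ethynyl}oxan-3-yl]propoxy}silane | CC(C)(C)[Si](C)(C)OCCC[C@H]1CC[C@H](C#C[Si](C(C)C)(C(C)C)C(C)C)OC1 | intermediate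
10 | 3-[(3S,6R)-6-ethynyloxan-3-yl]propan-1-ol | OCCC[C@H]1CC[C@H](C#C)OC1 | intermediate
11 | methyl 2-[(2R,5S)-5-(3-hydroxypropyl)oxan-2-yl]prop-2-enoate | OCCC[C@H]1CC[C@H](C(=C)C(=O)OC)OC1 | intermediate
12 | methyl 2-[(2R,5R)-5-(3-oxopropyl)oxan-2-yl]prop-2-enoate | O=CCC[C@H]1CC[C@H](C(=C)C(=O)OC)OC1 | intermediate
13 | 2-bromopropene | C=C(C)Br | starting material
14 | methyl 2-[(2R,5S)-5-(3-hydroxy-4-methylpent-4-en-1-yl)oxan-2-yl]prop-2-enoate (both carbinol epimers) | C=C(C)C(O)CC[C@H]1CC[C@H](C(=C)C(=O)OC)OC1 | intermediate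
15 | methyl 2-[(2R,5R)-5-[3-(ethenyloxy)-4-methylpent-4-en-1-yl]oxan-2-yl]prop-2-enoate (both ether-carbon epimers) | C=COC(CC[C@H]1CC[C@H](C(=C)C(=O)OC)OC1)C(C)=C | intermediate
16 | methyl 2-[(2R,5S)-5-[(3E)-4-methyl-7-oxohept-3-en-1-yl]oxan-2-yl]prop-2-enoate | O=CCC/C(C)=C/CC[C@H]1CC[C@H](C(=C)C(=O)OC)OC1 | intermediate
17 | 6-methylhept-5-en-2-one | CC(=O)CCC=C(C)C | starting material
18 | 6-methylhepta-1,5-dien-2-yl trifluoromethanesulfonate | C=C(OS(=O)(=O)C(F)(F)F)CCC=C(C)C | intermediate
19 | methyl 2-[(2R,5S)-5-[(3E,7R)-7-hydroxy-4,12-dimethyl-8-methylidenetrideca-3,11-dien-1-yl]oxan-2-yl]prop-2-enoate | C=C(CCC=C(C)C)[C@H](O)CC/C(C)=C/CC[C@H]1CC[C@H](C(=C)C(=O)OC)OC1 | intermediate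
20 | 2-[(2R,5S)-5-[(3E,7R)-7-hydroxy-4,12-dimethyl-8-methylidenetrideca-3,11-dien-1-yl]oxan-2-yl]prop-2-enoic acid | C=C(CCC=C(C)C)[C@H](O)CC/C(C)=C/CC[C@H]1CC[C@H](C(=C)C(=O)O)OC1 | target

Total step count: 10. Longest linear sequence: 9 (steps 1–7, 9, 10).

**Steps most likely to fail**

Step 2. The four stages share one flask. Boron–zinc exchange may be incomplete, the functionalised zinc reagent may transfer with eroded facial selectivity, and the metal alkoxide may undergo elimination or stay unreactive instead of closing the ring. The fallback sets out from 4 and returns at 9, building C2 by reagent-controlled ketone reduction instead of alkyl transfer. Hydroboration of 4 with 9-BBN and iodination (I2, NaOMe) should give tert-butyl{[(4S)-4-(bromomethyl)-6-iodohexyl]oxy}dimethylsilane F1. Selective iodine–lithium exchange (t-BuLi, Et2O/pentane, −78 °C) and addition to 5 should give (6S)-6-(bromomethyl)-9-[(tert-butyldimethylsilyl)oxy]-1-[tri(propan-2-yl)silyl]non-1-yn-3-ol F2 as both C3 epimers. Dess–Martin oxidation should give the ynone (6S)-6-(bromomethyl)-9-[(tert-butyldimethylsilyl)oxy]-1-[tri(propan-2-yl)silyl]non-1-yn-3-one F3. Transfer hydrogenation with RuCl(p-cymene)[(R,R)-TsDPEN] in i-PrOH should give (3R,6S)-6-(bromomethyl)-9-[(tert-butyldimethylsilyl)oxy]-1-[tri(propan-2-yl)silyl]non-1-yn-3-ol F4, and NaH in THF/DMF should then close the oxane to 9.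

Step 9. Enantiofacial discrimination at an unbiased aliphatic aldehyde may be insufficient, and the C7 epimer, remote from the ring centres, would be hard to remove. The fallback sets out from 16 and 18 and returns at 19. Ligand-free Ni/Cr coupling (CrCl2, NiCl2 cat., DMF) should give methyl 2-[(2R,5S)-5-[(3E)-7-hydroxy-4,12-dimethyl-8-methylidenetrideca-3,11-dien-1-yl]oxan-2-yl]prop-2-enoate F5 as both C7 epimers. Dess–Martin oxidation should give the enone methyl 2-[(2R,5S)-5-[(3E)-4,12-dimethyl-8-methylidene-7-oxotrideca-3,11-dien-1-yl]oxan-2-yl]prop-2-enoate F6. Reduction with (S)-2-methyl-CBS-oxazaborolidine and catecholborane in toluene at −78 °C, the branched alkenyl group acting as the large substituent, should give (7R)-19.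

Step 4. Hydropalladation of the propargylic ether may leak toward the linear enoate, and the acidic medium may open side reactions at the propargylic C–O bond or involve the free hydroxyl. The fallback sets out from 10 and returns at 11, fixing the regiochemistry in a separate hydrometalation. Hydrostannation with Bu3SnH and Mo(CO)3(CNt-Bu)3 (cat.) in THF at 55 °C should give the internal stannane 3-[(3S,6R)-6-[1-(tributylstannyl)ethenyl]oxan-3-yl]propan-1-ol F7. Iododestannylation (I2, CH2Cl2, 0 °C) should give 3-[(3S,6R)-6-(1-iodoethenyl)oxan-3-yl]propan-1-ol F8. Carbonylation with Pd(PPh3)4, CO (1 atm), MeOH and Et3N should then give 11.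

**Further compounds**

F1 | step 2 | tert-butyl{[(4S)-4-(bromomethyl)-6-iodohexyl]oxy}dimethylsilane | CC(C)(C)[Si](C)(C)OCCC[C@H](CBr)CCI
F2 | step 2 | (6S)-6-(bromomethyl)-9-[(tert-butyldimethylsilyl)oxy]-1-[tri(propan-2-yl)silyl]non-1-yn-3-ol (both C3 epimers) | CC(C)(C)[Si](C)(C)OCCC[C@H](CBr)CCC(O)C#C[Si](C(C)C)(C(C)C)C(C)C
F3 | step 2 | (6S)-6-(bromomethyl)-9-[(tert-butyldimethylsilyl)oxy]-1-[tri(propan-2-yl)silyl]non-1-yn-3-one | CC(C)(C)[Si](C)(C)OCCC[C@H](CBr)CCC(=O)C#C[Si](C(C)C)(C(C)C)C(C)C
F4 | step 2 | (3R,6S)-6-(bromomethyl)-9-[(tert-butyldimethylsilyl)oxy]-1-[tri(propan-2-yl)silyl]non-1-yn-3-ol | CC(C)(C)[Si](C)(C)OCCC[C@H](CBr)CC[C@@H](O)C#C[Si](C(C)C)(C(C)C)C(C)C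
F5 | step 9 | methyl 2-[(2R,5S)-5-[(3E)-7-hydroxy-4,12-dimethyl-8-methylidenetrideca-3,11-dien-1-yl]oxan-2-yl]prop-2-enoate (both C7 epimers) | C=C(CCC=C(C)C)C(O)CC/C(C)=C/CC[C@H]1CC[C@H](C(=C)C(=O)OC)OC1
F6 | step 9 | methyl 2-[(2R,5S)-5-[(3E)-4,12-dimethyl-8-methylidene-7-oxotrideca-3,11-dien-1-yl]oxan-2-yl]prop-2-enoate | C=C(CCC=C(C)C)C(=O)CC/C(C)=C/CC[C@H]1CC[C@H](C(=C)C(=O)OC)OC1
F7 | step 4 | 3-[(3S,6R)-6-[1-(tributylstannyl)ethenyl]oxan-3-yl]propan-1-ol | OCCC[C@H]1CC[C@H](C(=C)[Sn](CCCC)(CCCC)CCCC)OC1
F8 | step 4 | 3-[(3S,6R)-6-(1-iodoethenyl)oxan-3-yl]propan-1-ol | OCCC[C@H]1CC[C@H](C(=C)I)OC1
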